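**Retrosynthetic overview** (decalin numbering: C1 quaternary, C2 pentadienyl-bearing, C3=C4, C4a, C5–C8, C8a)
1. The tetramic acid is made last by Lacey–Dieckmann closure of a β-keto amide, which comes from the quaternary aldehyde 11 by two-carbon thioester homologation and coupling with L-threonine methyl ester.
2. Ring B is closed by a one-flask (3+3) annulation of iodo silyl enol ether 6 with (2E,4E,6E)-octatrienal 7: C4–C4a by alkyllithium addition to the aldehyde, C1–C2 by capture of the derived trienyl cation by the enol ether.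
3. Enabling feature: ring B is a cyclohexene whose C3=C4 bond separates two three-carbon units. C2–C3–C4 is an enal (C4 carbonyl carbon, C2 vinylogous and doubly allylic, so cation-bearing). C4a–C8a–C1 is a 1,3-dinucleophile (C1 is α to the acyl carbonyl, hence an enol carbon; C4a becomes C–Li).
4. Ring A, C1, the C1 methyl and the acyl carbon are the ten carbons of (−)-mintlactone 1. Hydrogenation relays C7a of the lactone to C8a (the C6 methyl ends axial on the trans-decalin); iodide opens the lactone with inversion to set C4a.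
5. Order of ring formation: ring A (chiral pool), ring B (step 5), pyrrolidine-2,4-dione (step 9).

Key step: step 5

Assumption: (−)-mintlactone (6R,7aR) is taken as a purchasable flavour-grade p-menthane lactone of natural configuration; the α-carbonyl centre carried through 2–5 is inconsequential because it becomes sp2 in 6.

Step 1
Reactants: 1 (−)-mintlactone
Product: 2 (3S,3aR,6R,7aR)-3,6-dimethylhexahydro-1-benzofuran-2(3H)-one
Conditions: H2 (50 bar), Rh/Al2O3, EtOAc, 25 °C
Reagents that add atoms: none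
Why: Catalytic syn hydrogenation should deliver both hydrogens to the tetrasubstituted butenolide double bond from the face of H-7a, away from the cyclohexane ring, so the all-cis lactone forms and C3a (later C8a) is set cis to the C6 methyl through the C7a relay.

Step 2
Reactants: 2 (3S,3aR,6R,7aR)-3,6-dimethylhexahydro-1-benzofuran-2(3H)-one
Product: 4 ethyl (2S)-2-[(1R,2S,4R)-2-iodo-4-methylcyclohexyl]propanoate, via trimethylsilyl ester 3 (not isolated)
Conditions: Me3SiI, CH2Cl2, 0 → 25 °C; then EtOH, 25 °C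
Reagents that add atoms: iodotrimethylsilane C[Si](C)(C)I; ethanol CCO
Why: Lactone cleavage with iodotrimethylsilane: the silylated lactone should be opened by iodide at the alkyl C–O carbon in an SN2 reaction with inversion, which places iodine trans to the propanoate side chain (later C4a), and ethanol converts the silyl ester into the ethyl ester.

Step 3
Reactants: 4 ethyl (2S)-2-[(1R,2S,4R)-2-iodo-4-methylcyclohexyl]propanoate
Product: 5 (2S)-2-[(1R,2S,4R)-2-iodo-4-methylcyclohexyl]propanal
Conditions: i-Bu2AlH, CH2Cl2, −78 °C; aq. potassium sodium tartrate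
Reagents that add atoms: none
Why: Partial ester reduction with i-Bu2AlH at low temperature should stop at the aluminium hemiacetal and give the aldehyde on work-up, the secondary iodide being inert.

Step 4
Reactants: 5 (2S)-2-[(1R,2S,4R)-2-iodo-4-methylcyclohexyl]propanal
Product: 6 {[2-((1R,2S,4R)-2-iodo-4-methylcyclohexyl)prop-1-en-1-yl]oxy}tri(propan-2-yl)silane (E/Z mixture)
Conditions: i-Pr3SiOSO2CF3, Et3N, CH2Cl2, 0 °C
Reagents that add atoms: tri(propan-2-yl)silyl trifluoromethanesulfonate CC(C)[Si](OS(=O)(=O)C(F)(F)F)(C(C)C)C(C)C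
Why: Soft enolisation (silyl enol ether formation) of the α-branched aldehyde should give the trisubstituted enol ether, which masks the carbonyl against the alkyllithium of step 5 and makes the future C1 a carbon nucleophile.

Step 5
Reactants: 6 {[2-((1R,2S,4R)-2-iodo-4-methylcyclohexyl)prop-1-en-1-yl]oxy}tri(propan-2-yl)silane; 7 (2E,4E,6E)-octa-2,4,6-trienal
Product: 11 (1R,2R,4aR,6R,8aS)-1,6-dimethyl-2-[(1E,3E)-penta-1,3-dien-1-yl]-1,2,4a,5,6,7,8,8a-octahydronaphthalene-1-carbaldehyde, via secondary cyclohexyllithium 8 (not isolated), via lithium trienyl alkoxide 9 (not isolated), via trienyl methanesulfonate 10 (not isolated)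
Conditions: t-BuLi (2.2 equiv), pentane–Et2O, −100 °C (6 added to the base); 7, −100 → −78 °C; then CH3SO2Cl, 2,6-lutidine, CH2Cl2, −78 → −20 °C; aq. NaHCO3
Reagents that add atoms: none
Why: Proposed new method: iodine–lithium exchange with retention should give the configurationally stable secondary cyclohexyllithium 8, which adds 1,2 to trienal 7 to form the C4–C4a bond; mesylation of alkoxide 9 then lets 10 ionise to a heptatrienyl cation that is captured at C2 by the tethered silyl enol ether carbon (C1), and loss of the silyl group releases the aldehyde. The closest known reaction types are the stereoretentive low-temperature exchange of secondary alkyl iodides followed by carbonyl addition, and the cation–olefin (intramolecular Mukaiyama-type SN1) allylation of silyl enol ethers by allylic cations. Ring B closes as a six-membered ring, endo with respect to the allyl cation (the C3=C4 double bond ends inside the ring) and exo with respect to the enol double bond. C4a keeps the trans relationship to the C8a side chain set in step 2; C2 is set by the chair-like closure on the trans-diequatorial cyclohexane, with the pentadienyl group equatorial; C1 is set by allylic strain in the enol ether, which holds H-8a in the enol plane so that the formyl carbon ends equatorial (cis to H-8a) and the methyl axial. The step needs 1,2- over conjugate addition (hard alkyllithium at −100 °C), capture at C2 rather than at the remote cation termini (only C2 closes a six-membered ring), and ring closure faster than proton loss from the cation (intramolecular nucleophile, buffered medium).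

Step 6
Reactants: 11 (1R,2R,4aR,6R,8aS)-1,6-dimethyl-2-[(1E,3E)-penta-1,3-dien-1-yl]-1,2,4a,5,6,7,8,8a-octahydronaphthalene-1-carbaldehyde; 12 S-tert-butyl ethanethioate
Product: 14 S-tert-butyl 3-[(1R,2R,4aR,6R,8aS)-1,6-dimethyl-2-[(1E,3E)-penta-1,3-dien-1-yl]-1,2,4a,5,6,7,8,8a-octahydronaphthalen-1-yl]-3-hydroxypropanethioate (carbinol epimers), via lithium thioester enolate 13 (not isolated)
Conditions: LiN(i-Pr)2, THF, −78 °C, 12; then 11, −78 °C; aq. NH4Cl
Reagents that add atoms: none
Why: Aldol addition of the lithium thioester enolate to the non-enolisable neopentyl aldehyde should give the β-hydroxy thioester; the new carbinol centre is removed in step 7, so its configuration is immaterial.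

Step 7
Reactants: 14 S-tert-butyl 3-[(1R,2R,4aR,6R,8aS)-1,6-dimethyl-2-[(1E,3E)-penta-1,3-dien-1-yl]-1,2,4a,5,6,7,8,8a-octahydronaphthalen-1-yl]-3-hydroxypropanethioate
Product: 15 S-tert-butyl 3-[(1R,2R,4aR,6R,8aS)-1,6-dimethyl-2-[(1E,3E)-penta-1,3-dien-1-yl]-1,2,4a,5,6,7,8,8a-octahydronaphthalen-1-yl]-3-oxopropanethioate
Conditions: Dess–Martin periodinane, NaHCO3, CH2Cl2, 0 → 25 °C
Reagents that add atoms: none
Why: Dess–Martin oxidation of the secondary alcohol should give the β-keto thioester under neutral conditions that leave the polyene and the quaternary centre untouched.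

Step 8
Reactants: 15 S-tert-butyl 3-[(1R,2R,4aR,6R,8aS)-1,6-dimethyl-2-[(1E,3E)-penta-1,3-dien-1-yl]-1,2,4a,5,6,7,8,8a-octahydronaphthalen-1-yl]-3-oxopropanethioate; 16 L-threonine methyl ester hydrochloride
Product: 17 methyl N-{3-[(1R,2R,4aR,6R,8aS)-1,6-dimethyl-2-[(1E,3E)-penta-1,3-dien-1-yl]-1,2,4a,5,6,7,8,8a-octahydronaphthalen-1-yl]-3-oxopropanoyl}-L-threoninate
Conditions: AgOCOCF3, Et3N, THF, 0 °C
Reagents that add atoms: none
Why: Silver-assisted aminolysis of the thioester by the free amine should give the β-keto amide chemoselectively at nitrogen, with both stereocentres of L-threonine carried through unchanged.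

Step 9
Reactants: 17 methyl N-{3-[(1R,2R,4aR,6R,8aS)-1,6-dimethyl-2-[(1E,3E)-penta-1,3-dien-1-yl]-1,2,4a,5,6,7,8,8a-octahydronaphthalen-1-yl]-3-oxopropanoyl}-L-threoninate
Product: 18 (5S)-3-{[(1R,2R,4aR,6R,8aS)-1,6-dimethyl-2-[(1E,3E)-penta-1,3-dien-1-yl]-1,2,4a,5,6,7,8,8a-octahydronaphthalen-1-yl]carbonyl}-4-hydroxy-5-[(1R)-1-hydroxyethyl]-1,5-dihydro-2H-pyrrol-2-one
Conditions: NaOMe, MeOH, 25 °C (short contact time); aq. HCl to pH 3
Reagents that add atoms: none
Why: Lacey–Dieckmann cyclisation: the β-keto amide enolate should attack the methyl ester to close the pyrrolidine-2,4-dione, isolated as the enolised 3-acyl tetramic acid after acidification, with C5 keeping the L-threonine configuration if exposure to base is short.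

**Compound list**
1 | (−)-mintlactone, (6R,7aR)-3,6-dimethyl-5,6,7,7a-tetrahydro-1-benzofuran-2(4H)-one | CC1=C2CC[C@@H](C)C[C@H]2OC1=O | starting material
2 | (3S,3aR,6R,7aR)-3,6-dimethylhexahydro-1-benzofuran-2(3H)-one (all-cis) | C[C@H]1[C@H]2CC[C@@H](C)C[C@H]2OC1=O | intermediate
3 | trimethylsilyl (2S)-2-[(1R,2S,4R)-2-iodo-4-methylcyclohexyl]propanoate | C[C@H](C(=O)O[Si](C)(C)C)[C@H]1CC[C@@H](C)C[C@@H]1I | intermediate
4 | ethyl (2S)-2-[(1R,2S,4R)-2-iodo-4-methylcyclohexyl]propanoate | CCOC(=O)[C@@H](C)[C@H]1CC[C@@H](C)C[C@@H]1I | intermediate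
5 | (2S)-2-[(1R,2S,4R)-2-iodo-4-methylcyclohexyl]propanal | O=C[C@@H](C)[C@H]1CC[C@@H](C)C[C@@H]1I | intermediate
6 | {[2-((1R,2S,4R)-2-iodo-4-methylcyclohexyl)prop-1-en-1-yl]oxy}tri(propan-2-yl)silane, E/Z mixture | CC(C)[Si](OC=C(C)[C@H]1CC[C@@H](C)C[C@@H]1I)(C(C)C)C(C)C | intermediate
7 | (2E,4E,6E)-octa-2,4,6-trienal | C/C=C/C=C/C=C/C=O | starting material
8 | [(1S,2S,5R)-5-methyl-2-(1-{[tri(propan-2-yl)silyl]oxy}prop-1-en-2-yl)cyclohexyl]lithium (lithium in place of iodine, retention) | CC(C)[Si](OC=C(C)[C@H]1CC[C@@H](C)C[C@@H]1[Li])(C(C)C)C(C)C | intermediate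
9 | lithium (2E,4E,6E)-1-[(1S,2S,5R)-5-methyl-2-(1-{[tri(propan-2-yl)silyl]oxy}prop-1-en-2-yl)cyclohexyl]octa-2,4,6-trien-1-olate (carbinol epimers) | CC(C)[Si](OC=C(C)[C@H]1CC[C@@H](C)C[C@@H]1C(O[Li])/C=C/C=C/C=C/C)(C(C)C)C(C)C | intermediate
10 | (2E,4E,6E)-1-[(1S,2S,5R)-5-methyl-2-(1-{[tri(propan-2-yl)silyl]oxy}prop-1-en-2-yl)cyclohexyl]octa-2,4,6-trien-1-yl methanesulfonate (carbinol epimers) | CC(C)[Si](OC=C(C)[C@H]1CC[C@@H](C)C[C@@H]1C(OS(C)(=O)=O)/C=C/C=C/C=C/C)(C(C)C)C(C)C | intermediate
11 | (1R,2R,4aR,6R,8aS)-1,6-dimethyl-2-[(1E,3E)-penta-1,3-dien-1-yl]-1,2,4a,5,6,7,8,8a-octahydronaphthalene-1-carbaldehyde | C/C=C/C=C/[C@@H]1C=C[C@H]2C[C@H](C)CC[C@@H]2[C@@]1(C)C=O | intermediate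
12 | S-tert-butyl ethanethioate | CC(=O)SC(C)(C)C | starting material
13 | lithium 1-(tert-butylsulfanyl)ethen-1-olate | C=C(O[Li])SC(C)(C)C | intermediate
14 | S-tert-butyl 3-[(1R,2R,4aR,6R,8aS)-1,6-dimethyl-2-[(1E,3E)-penta-1,3-dien-1-yl]-1,2,4a,5,6,7,8,8a-octahydronaphthalen-1-yl]-3-hydroxypropanethioate (carbinol epimers) | C/C=C/C=C/[C@@H]1C=C[C@H]2C[C@H](C)CC[C@@H]2[C@@]1(C)C(O)CC(=O)SC(C)(C)C | intermediate
15 | S-tert-butyl 3-[(1R,2R,4aR,6R,8aS)-1,6-dimethyl-2-[(1E,3E)-penta-1,3-dien-1-yl]-1,2,4a,5,6,7,8,8a-octahydronaphthalen-1-yl]-3-oxopropanethioate | C/C=C/C=C/[C@@H]1C=C[C@H]2C[C@H](C)CC[C@@H]2[C@@]1(C)C(=O)CC(=O)SC(C)(C)C | intermediate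
16 | L-threonine methyl ester hydrochloride | COC(=O)[C@@H](N)[C@@H](C)O.Cl | starting material
17 | methyl N-{3-[(1R,2R,4aR,6R,8aS)-1,6-dimethyl-2-[(1E,3E)-penta-1,3-dien-1-yl]-1,2,4a,5,6,7,8,8a-octahydronaphthalen-1-yl]-3-oxopropanoyl}-L-threoninate | C/C=C/C=C/[C@@H]1C=C[C@H]2C[C@H](C)CC[C@@H]2[C@@]1(C)C(=O)CC(=O)N[C@H](C(=O)OC)[C@@H](C)O | intermediate
18 | (5S)-3-{[(1R,2R,4aR,6R,8aS)-1,6-dimethyl-2-[(1E,3E)-penta-1,3-dien-1-yl]-1,2,4a,5,6,7,8,8a-octahydronaphthalen-1-yl]carbonyl}-4-hydroxy-5-[(1R)-1-hydroxyethyl]-1,5-dihydro-2H-pyrrol-2-one | C/C=C/C=C/[C@@H]1C=C[C@H]2C[C@H](C)CC[C@@H]2[C@@]1(C)C(=O)C1=C(O)[C@H]([C@@H](C)O)NC1=O | target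

Total step count: 9
Longest linear sequence: 9 steps (1 to 18)

**Steps most likely to fail**

Step 5 (Proposed new method). The heptatrienyl cation may lose a proton to a tetraene, or the enol ether may be desilylated, before ring closure; the lithium-bearing carbon may also lose its configuration if the exchange is not kept cold and brief. The fallback uses known chemistry and a palladium π-allyl instead of a free cation. It sets out from 6: the same exchange and addition to 7 are followed by aqueous work-up to isolate the trienol F1. Methyl chloroformate and pyridine should convert it into the allylic methyl carbonate F2. Pd2(dba)3 with 1,2-bis(diphenylphosphino)ethane in THF should then effect a Tsuji–Trost allylation of the silyl enol ether: zerovalent palladium ionises the carbonate, the released methoxide removes the silyl group, and the enolate attacks the only allyl terminus that closes a six-membered ring. The fallback comes back to the route at 11.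

Step 2. Elimination to a cyclohexene acid under the acidic iodide conditions, or relactonisation of the iodo ester, may outrun the SN2 opening. The fallback replaces lactone C–O cleavage by reduction and displacement at a free alcohol, and sets out from 2. LiAlH4 in THF should give the diol F3, t-BuMe2SiCl and imidazole the primary silyl ether F4, and an Appel reaction (I2, PPh3, imidazole) the iodide F5 with the same inversion at the ring carbon. Bu4NF should then free the iodo alcohol F6, and Dess–Martin oxidation brings the fallback back to the route at 5.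

Step 9. Epimerisation at C5 of the tetramic acid, or base-induced degradation of the unprotected hydroxyethyl side chain, may occur under methoxide. The fallback sets out from 15 and uses a protected amino ester and a fluoride-induced ring closure. Silver-assisted aminolysis with commercial methyl O-tert-butyl-L-threoninate hydrochloride should give the tert-butyl ether amide F7. Bu4NF in THF should close the ring to the O-tert-butyl tetramic acid F8, and CF3CO2H in CH2Cl2 at 0 °C should remove the ether, which brings the fallback back to the route at 18.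

**Further compounds**
F1 | step 5 | (2E,4E,6E)-1-[(1S,2S,5R)-5-methyl-2-(1-{[tri(propan-2-yl)silyl]oxy}prop-1-en-2-yl)cyclohexyl]octa-2,4,6-trien-1-ol (carbinol epimers) | CC(C)[Si](OC=C(C)[C@H]1CC[C@@H](C)C[C@@H]1C(O)/C=C/C=C/C=C/C)(C(C)C)C(C)C
F2 | step 5 | methyl (2E,4E,6E)-1-[(1S,2S,5R)-5-methyl-2-(1-{[tri(propan-2-yl)silyl]oxy}prop-1-en-2-yl)cyclohexyl]octa-2,4,6-trien-1-yl carbonate (carbinol epimers) | CC(C)[Si](OC=C(C)[C@H]1CC[C@@H](C)C[C@@H]1C(OC(=O)OC)/C=C/C=C/C=C/C)(C(C)C)C(C)C
F3 | step 2 | (2S)-2-[(1R,2R,4R)-2-hydroxy-4-methylcyclohexyl]propan-1-ol | OC[C@@H](C)[C@H]1CC[C@@H](C)C[C@H]1O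
F4 | step 2 | (1R,2R,5R)-2-[(2S)-1-{[tert-butyl(dimethyl)silyl]oxy}propan-2-yl]-5-methylcyclohexan-1-ol | CC(C)(C)[Si](C)(C)OC[C@@H](C)[C@H]1CC[C@@H](C)C[C@H]1O
F5 | step 2 | tert-butyl{[(2S)-2-((1R,2S,4R)-2-iodo-4-methylcyclohexyl)propyl]oxy}dimethylsilane | CC(C)(C)[Si](C)(C)OC[C@@H](C)[C@H]1CC[C@@H](C)C[C@@H]1I
F6 | step 2 | (2S)-2-[(1R,2S,4R)-2-iodo-4-methylcyclohexyl]propan-1-ol | OC[C@@H](C)[C@H]1CC[C@@H](C)C[C@@H]1I
F7 | step 9 | methyl O-tert-butyl-N-{3-[(1R,2R,4aR,6R,8aS)-1,6-dimethyl-2-[(1E,3E)-penta-1,3-dien-1-yl]-1,2,4a,5,6,7,8,8a-octahydronaphthalen-1-yl]-3-oxopropanoyl}-L-threoninate | C/C=C/C=C/[C@@H]1C=C[C@H]2C[C@H](C)CC[C@@H]2[C@@]1(C)C(=O)CC(=O)N[C@H](C(=O)OC)[C@@H](C)OC(C)(C)C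
F8 | step 9 | (5S)-5-[(1R)-1-tert-butoxyethyl]-3-{[(1R,2R,4aR,6R,8aS)-1,6-dimethyl-2-[(1E,3E)-penta-1,3-dien-1-yl]-1,2,4a,5,6,7,8,8a-octahydronaphthalen-1-yl]carbonyl}-4-hydroxy-1,5-dihydro-2H-pyrrol-2-one | C/C=C/C=C/[C@@H]1C=C[C@H]2C[C@H](C)CC[C@@H]2[C@@]1(C)C(=O)C1=C(O)[C@H]([C@@H](C)OC(C)(C)C)NC1=O
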